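Structural features

The target 15 is a spiro meroterpenoid of three rings. Ring A is an enolised 2-acylcyclohexane-1,3,5-trione (a dearomatised acylphloroglucinol): C3 carries the (2R)-2-methylbutanoyl group, C4 the enol hydroxyl, C5 is quaternary (methyl and prenyl), and C1, held between the C2 and C6 ketones, is the spiro atom. Atom labels follow the spiro name of 15: C1–C6 for ring A and C1'–C7a' for the hydrindane, C5' being the same atom as C1. Ring B (cyclohexane) shares that atom with ring A and is cis-fused through C3a'–C7a' to ring C (cyclopentane). Of the seven stereocentres, four are contiguous (C3', C3a', C7a', C7'); the carbinol carbons C3' and C7' each bear methyl and hydroxyl and each is bonded to one ring-fusion carbon. The spiro carbon is insulated from them by C4'H2 and C6'H2, C5 lies 1,3 to it across the C6 ketone, and the side-chain centre is remote. Fragile elements are the acidic, chelating β-triketone enol, the enolisable α-centre of the acyl chain, the 2,2-disubstituted 1,3-dione (retro-Claisen), two tertiary alcohols that dehydrate under acid, and the prenyl alkene. The real difficulty is the pair of all-carbon quaternary centres C1 and C5, which must match terpene stereocentres with which they share no ring when they are made. The key step exploits the fact that C7' (methyl, hydroxyl) is bonded to the ring-fusion carbon C7a' and, through C6', to the spiro carbon: this is the retron of an intramolecular carbonyl-ene reaction of a methyl ketone with a C7a'=C1' alkene of ring C, the C2' hydrogen ending on oxygen.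

Logic of the disconnections

15 ⇒ 14. No skeletal bond is cut. The C1'–C2' single bond is read as a reduced alkene, because an alkene at exactly this position is what an ene reaction leaves behind when C7a' becomes substituted. The gain is that 15 becomes the direct descendant of a ring-forming step. The forward step must reduce the ring C alkene and leave the prenyl alkene and the enol alone.

14 ⇒ 13. The C7'–C7a' bond is cut; the C7' hydroxyl returns to a ketone and the alkene returns from C1'=C2' to C7a'=C1'. This single cut removes ring B and two stereocentres (C7', C7a') and leaves two simple side arms on the future spiro carbon. The forward step must pick the methyl ketone among four carbonyl groups and the ring C alkene among three C=C bonds, and must place the C7' hydroxyl cis to C1'.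

13 ⇒ 11 + 12. The C1–C6' bond is cut: an α-haloketone and a trione enolate. C1 becomes trigonal again, so one quaternary stereocentre disappears. The forward alkylation must go to carbon, not oxygen, and must enter on the methyl face of C5, anti to prenyl. The 2-oxopropyl group has to be introduced last, because the last group at C1 is the one that ends cis to the C5 methyl.

11 ⇒ 8 + 9 + 2 (through 10). C4' is excised as a one-carbon linchpin: C1–C4' is a condensation bond and C4'–C3a' an ene bond, the C7a'=C1' alkene being the transposed alkene of 2. This splits the molecule into its aromatic-derived and terpene-derived halves and removes the C3a' stereocentre. The forward step needs the ene mode rather than cycloaddition or self-condensation of 10, and attack on the hydroxyl face of 2. Regiochemistry is fixed, since only the alkene carbon next to the carbinol has a partner hydrogen across the ring.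

8 ⇒ 6 + 7. The bond from C5 to the prenyl CH2 is cut, which restores the aromatic ring and removes the quaternary stereocentre C5. The forward step is an alkylative dearomatisation that must occur at the methyl-bearing ring carbon and must select one face of a flat phenolate. This centre has no neighbour to lean on, so a chiral catalyst is required.

6 ⇒ 4 + 3 (through 5). The aryl–carbonyl bond is cut (Friedel–Crafts retron). The two free positions of 4 are equivalent, so no regiochemistry arises. The only demand is that the α-stereocentre of 3 survives acyl activation.

2 ⇒ 1. The ring alkene is opened to two alkenes (metathesis retron), which leads to a cheap chiral-pool alcohol that already holds the C3' stereocentre. The forward ring closure has no stereochemical task.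

Other disconnections considered

Alternative 1: The cut is at C5'–C4', C3a'–C7a' and C5'–C6', so rings B and C fall apart at once into (S)-linalool 1 and dimethyl malonate A1. In the forward key step Mn(OAc)3 (trivalent manganese) oxidises A1 to the malonyl radical, which adds to the vinyl CH2 of 1; the adduct radical closes ring C 5-exo on the trisubstituted alkene, and Cu(OAc)2 (divalent copper) turns the tertiary radical into an isopropenyl group. A second oxidation of the now monoalkylated malonate closes ring B 6-endo on that group and ends as the exocyclic methylene of the hydrindane gem-diester A2. In its favour: three C–C bonds, two rings and the cis fusion in one flask from two bulk chemicals. All ten carbons of 1 are kept, whereas the chosen plan discards 2-methylpropene and buys three carbons back as 12; on atom economy and bonds per step this alternative is the better one. Its tolerance of free hydroxyl groups is at least equal to that of a Lewis-acid step. Against it here: the C3' centre offers only methyl versus hydroxyl to bias the radical closure, so the C3'/C3a' relationship would be expected as a mixture. C7' arrives as a methylene and must be hydrated later without facial control, whereas the ene transition state of the chosen plan fixes it. Most seriously, A2 has only a malonate where ring A must stand; the acylated trione with its C5 quaternary centre has to be grown from two esters, and the spiro carbon becomes stereogenic in that process with nothing to control it. Comparison: structurally A2 solves the hydrindane better and the chosen route solves ring A better (two steps from an aromatic). Mechanistically a radical cascade stands against a pericyclic closure with built-in control at C7'. In step count the cascade itself is unbeatable, but the ring A construction that must follow would be expected to make the whole sequence longer than seven steps.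

Alternative 2: The cut is at C1–C4' and C3'–C3a' (made together); ring B is closed afterwards at C1–C6'. The photosubstrate A3 is ring A bearing on C1 an acyl chain (C3' as acyl carbon) that ends in a vinyl group and carries the C7' unit as a 2-methyloxiranyl substituent. Irradiation adds the enol C1=C3' bond across the vinyl group, C3' to the inner carbon (five-membered ring C, as the rule of five predicts) and C1 to the terminal CH2; the cyclobutanol opens by retro-aldol to the 1,5-diketone A4. Epoxide opening by C1 would then close ring B, and methyl addition to the C3' ketone would finish the skeleton. In its favour: the C1–C4'–C3a' link, the weakest point of the chosen route (an intermolecular ene reaction), is made intramolecularly by a reaction designed for this 1,5-dicarbonyl outcome; on this point the alternative is the better plan. C7' would be carried in as a defined epoxide rather than induced. Ring A comes from the same aromatic chemistry, so the two plans are equal there, including the unsolved C1/C5 relationship. Against: an acidic triketone and a 2,2-disubstituted epoxide must coexist through acylation and photolysis, and the prenyl alkene and the second enolised acyl group are competing partners for the excited enol. C3a' is set only by the preference of the bicyclic photoadduct, and the epoxide would come from an isopropenyl group without facial bias. The late methyl addition must be chemoselective among five carbonyls and anti to C4', whereas the chosen plan imports C3' unchanged from 1. Comparison: a photocycloaddition–fragmentation stands against a thermal pericyclic step. The limonene-derived acid, its C-acylation and two operations after photolysis would be expected to exceed the present step count.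

Alternative 3: The cut is at C1–C6, the bond between the spiro carbon and the ketone next to C5; the acyl group on C3 is added last. The open-chain β-diketone A5 has its C2 carbonyl on the ring B carbon C5' and its C4 carbonyl on the quaternary C5, which also bears the C6 ester. Double deprotonation places the second charge on C5', and this carbon attacks the ester (Dieckmann-type Claisen) to give the spiro trione A6 with both tertiary alcohols as triethylsilyl ethers. In its favour: C5 can be made and purified in a small acyclic fragment by established asymmetric alkylation or desymmetrisation of a malonate; this is better absolute control than any dearomatisation and is the point on which this alternative is superior. The spiro centre would form under the bias of the ring B chair, a more tangible influence than the 1,3-induction across a ketone used in step 5, and the acidic product drives the condensation. Against: the hydrindane with four stereocentres must first be made by a route of its own, protected twice and deprotected. A ring-bound tertiary carbanion must acylate through a crowded transition state in competition with O-acylation, and the (R)-acyl chain must be attached to a hindered trione at the very end. Comparison: structurally it replaces the cheap aromatic ring A by a de novo ring. Mechanistically, reliable ionic condensation chemistry stands against one pericyclic step. In step economy it is linear and would be expected to need about twice as many operations.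

Key step: step 6

Remarks on the chemistry (assumptions and conventions)
- (S)-1 of high enantiomeric purity is assumed to be purchasable; any enantiomeric impurity would appear at 13 as a separable diastereomer.
- Ring A is written throughout as the C4 enol; other enol tautomers are the same compound.
- The configurations of 13 and 14 were rederived from 15 centre by centre and agree at every shared centre; (S)-1 supplies C3' and (R)-3 the side chain, so no structure needed correction.
- Origin of the stereocentres: side chain from 3; C3' from 1; C5 in step 3; C3a' in step 4; C1 in step 5; C7a' and C7' in step 6.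
- The sense of induction of the chiral ammonium salt in step 3 must be established by an early correlation, which settles the choice between the pseudo-enantiomeric salts.

Step 1
Reactants: 1 (S)-linalool [(3S)-3,7-dimethylocta-1,6-dien-3-ol]
Product: 2 (1S)-1-methylcyclopent-2-en-1-ol
Conditions: second-generation Grubbs catalyst RuCl2(=CHPh)(H2IMes)(PCy3) (0.5 mol%), CH2Cl2, 40 °C
Reagents that add atoms: none
Why: Ring-closing metathesis of the 1,6-diene: the ruthenium carbene loads on the vinyl group next to the free tertiary hydroxyl and closes on the trisubstituted alkene with loss of volatile 2-methylpropene; the carbinol stereocentre is not involved and stays (S).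

Step 2
Reactants: 3 (2R)-2-methylbutanoic acid; 4 2-methylbenzene-1,3,5-triol (2-methylphloroglucinol)
Product: 6 (2R)-2-methyl-1-(2,4,6-trihydroxy-3-methylphenyl)butan-1-one, via (2R)-2-methylbutanoyl chloride 5 (not isolated)
Conditions: (COCl)2, DMF (cat.), CH2Cl2, 0 °C to rt; then 4, AlCl3 (3.5 equiv), PhNO2/CH2Cl2, 0 °C to rt; 1 M HCl
Reagents that add atoms: none
Why: Friedel–Crafts acylation of the very electron-rich arene by the acid chloride made in the same flask; the two free ring positions of 4 are equivalent, so one C-acyl product can form, and any O-acyl ester is carried to carbon by AlCl3 (Fries). Working at or below room temperature without base protects the α-stereocentre.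

Step 3
Reactants: 6 (2R)-2-methyl-1-(2,4,6-trihydroxy-3-methylphenyl)butan-1-one; 7 1-bromo-3-methylbut-2-ene (prenyl bromide)
Product: 8 (6S)-3,5-dihydroxy-6-methyl-4-[(2R)-2-methylbutanoyl]-6-(3-methylbut-2-en-1-yl)cyclohexa-2,4-dien-1-one
Conditions: N-(9-anthracenylmethyl)cinchoninium or -cinchonidinium bromide (10 mol%, one pseudo-enantiomer, as required for 8), CsOH·H2O (2.2 equiv), PhMe/CH2Cl2, −40 °C; 1 M HCl
Reagents that add atoms: none
Why: Asymmetric phase-transfer alkylation that dearomatises the ring (alkylative dearomatisation of an acylphloroglucinol): the phenolate of 6 is most electron-rich at the methyl-bearing carbon, and SN2 attack on 7 there creates the quaternary C5, which cannot rearomatise. The chiral ammonium cation pairs with the phenolate and shields one face, which sets C5; the (S) sense must be confirmed, the two pseudo-enantiomeric salts giving opposite faces. Any C5 epimer is a diastereomer (the acyl chain is homochiral) and is removed at 13 at the latest.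

Step 4
Reactants: 8 (6S)-3,5-dihydroxy-6-methyl-4-[(2R)-2-methylbutanoyl]-6-(3-methylbut-2-en-1-yl)cyclohexa-2,4-dien-1-one; 9 formaldehyde (used as paraformaldehyde); 2 (1S)-1-methylcyclopent-2-en-1-ol
Product: 11 (6S)-3,5-dihydroxy-2-{[(1R,5S)-5-hydroxy-5-methylcyclopent-2-en-1-yl]methyl}-6-methyl-4-[(2R)-2-methylbutanoyl]-6-(3-methylbut-2-en-1-yl)cyclohexa-2,4-dien-1-one, via methylene trione 10 (not isolated)
Conditions: (CH2O)n (2 equiv), 2 (5 equiv, excess recovered), NaOAc (1 equiv), 1,4-dioxane, 70 °C
Reagents that add atoms: none
Why: Knoevenagel condensation of the remaining ring CH of 8 with formaldehyde gives the methylene trione 10, an electron-poor enophile of the quinone-methide type, which undergoes an intermolecular Alder-ene reaction with 2; only the alkene carbon next to the carbinol can be attacked in the ene mode (the other would need a hydrogen on the quaternary carbon), so the C4'–C3a' bond forms and the alkene moves to the position needed later. The free hydroxyl of 2 hydrogen-bonds to a carbonyl of 10 and is smaller than the methyl group, so the enophile arrives on the hydroxyl face, which sets C3a' (R) cis to OH. The excess of 2 and the buffered medium are chosen to outrun self-condensation of 10 and to spare the tertiary allylic alcohol.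

Step 5
Reactants: 11 (6S)-3,5-dihydroxy-2-{[(1R,5S)-5-hydroxy-5-methylcyclopent-2-en-1-yl]methyl}-6-methyl-4-[(2R)-2-methylbutanoyl]-6-(3-methylbut-2-en-1-yl)cyclohexa-2,4-dien-1-one; 12 1-chloropropan-2-one (chloroacetone)
Product: 13 (2R,6S)-5-hydroxy-2-{[(1R,5S)-5-hydroxy-5-methylcyclopent-2-en-1-yl]methyl}-6-methyl-4-[(2R)-2-methylbutanoyl]-6-(3-methylbut-2-en-1-yl)-2-(2-oxopropyl)cyclohex-4-ene-1,3-dione
Conditions: NaOMe (2.0 equiv), MeOH, −10 °C; 12 (1.2 equiv), −10 to 10 °C; AcOH
Reagents that add atoms: none
Why: SN2 C-alkylation of a β-dicarbonyl dianion by an α-haloketone: two equivalents of methoxide remove both enol protons, the only ring carbon that still has a hydrogen (C1) is the nucleophile, and methanol solvation of oxygen favours C- over O-alkylation. The electrophile approaches the flat enolate 1,3 to C5 on the face of the small methyl group, away from the prenyl chain, which sets C1 (R); the minor C1 epimer is removed by chromatography. After alkylation the product is a weakly basic triketone anion, so no base remains to trigger aldol closure of the new 1,4-diketone or retro-Claisen opening.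

Step 6
Reactants: 13 (2R,6S)-5-hydroxy-2-{[(1R,5S)-5-hydroxy-5-methylcyclopent-2-en-1-yl]methyl}-6-methyl-4-[(2R)-2-methylbutanoyl]-6-(3-methylbut-2-en-1-yl)-2-(2-oxopropyl)cyclohex-4-ene-1,3-dione
Product: 14 (1R,5S,3'S,3a'R,7'S,7a'R)-3',4,7'-trihydroxy-3',5,7'-trimethyl-3-[(2R)-2-methylbutanoyl]-5-(3-methylbut-2-en-1-yl)-3',3a',4',6',7',7a'-hexahydrospiro[cyclohex-3-ene-1,5'-indene]-2,6-dione
Conditions: Me2AlCl (4 equiv), CH2Cl2, −78 to 0 °C; 1 M HCl
Reagents that add atoms: none
Why: Me2AlCl first turns the enol and the C3' hydroxyl into an aluminium chelate and an aluminium alkoxide (methane is lost) and the excess binds the unhindered methyl ketone; the activated carbonyl carbon then bonds to C7a' while the C2' hydrogen on the same face passes to oxygen through a six-centre transition state and the alkene moves to C1'=C2' (intramolecular carbonyl-ene reaction). The closest known reaction type is the Lewis-acid-promoted type 1 ene cyclisation of ε,ζ-unsaturated ketones to cyclohexanols. Ring B closes in the 6-exo mode: the attacked alkene carbon C7a' lies inside the new six-membered ring and C1' outside it. C7a' is controlled by the tether: C4', C5' and C6' hang from C3a' on one face of ring C, so the carbonyl carbon can reach C7a' only from that face, which gives the cis ring fusion. C7' is controlled by the hydrogen transfer: the oxygen must lie under ring C next to the C2' hydrogen, which puts the hydroxyl axial on ring B and cis to C1' and leaves the methyl group equatorial on the convex face. The step needs chemoselectivity among four carbonyl groups and three alkenes; it is secured because the triketone is tied up as its aluminium chelate, the C6 ketone is flanked by two quaternary carbons and could close only a five-membered ring, and the prenyl alkene could be reached only through a seven-membered ring. The new alkene creates no stereocentre, and the aluminium on the C3' oxygen, which sits on the reacting face, can only help to hold the ketone oxygen where it is needed.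

Step 7
Reactants: 14 (1R,5S,3'S,3a'R,7'S,7a'R)-3',4,7'-trihydroxy-3',5,7'-trimethyl-3-[(2R)-2-methylbutanoyl]-5-(3-methylbut-2-en-1-yl)-3',3a',4',6',7',7a'-hexahydrospiro[cyclohex-3-ene-1,5'-indene]-2,6-dione
Product: 15 (1R,5S,3'S,3a'R,7'S,7a'R)-3',4,7'-trihydroxy-3',5,7'-trimethyl-3-[(2R)-2-methylbutanoyl]-5-(3-methylbut-2-en-1-yl)-1',2',3',3a',4',6',7',7a'-octahydrospiro[cyclohex-3-ene-1,5'-indene]-2,6-dione (target)
Conditions: 2-nitrobenzenesulfonylhydrazide (3 equiv), Et3N, CH2Cl2, rt
Reagents that add atoms: none
Why: Diimide, released from the sulfonylhydrazide by Et3N, delivers two hydrogens in a concerted syn transfer and reacts much faster with the cis-disubstituted ring alkene than with the trisubstituted prenyl alkene or the conjugated tetrasubstituted enol; ketones, the enol and the tertiary alcohols are inert and no metal is present to isomerise the prenyl group. No stereocentre is formed or touched.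

Compound list
1 | (S)-linalool, (3S)-3,7-dimethylocta-1,6-dien-3-ol | C=C[C@@](C)(O)CCC=C(C)C | starting material
2 | (1S)-1-methylcyclopent-2-en-1-ol | C1=C[C@@](C)(O)CC1 | intermediate
3 | (2R)-2-methylbutanoic acid | CC[C@@H](C)C(O)=O | starting material
4 | 2-methylbenzene-1,3,5-triol (2-methylphloroglucinol) | Cc1c(O)cc(O)cc1O | starting material
5 | (2R)-2-methylbutanoyl chloride | CC[C@@H](C)C(Cl)=O | intermediate (not isolated)
6 | (2R)-2-methyl-1-(2,4,6-trihydroxy-3-methylphenyl)butan-1-one | CC[C@@H](C)C(=O)c1c(O)cc(O)c(C)c1O | intermediate
7 | 1-bromo-3-methylbut-2-ene (prenyl bromide) | CC(C)=CCBr | starting material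
8 | (6S)-3,5-dihydroxy-6-methyl-4-[(2R)-2-methylbutanoyl]-6-(3-methylbut-2-en-1-yl)cyclohexa-2,4-dien-1-one | CC[C@@H](C)C(=O)C1=C(O)[C@](C)(CC=C(C)C)C(=O)C=C1O | intermediate
9 | formaldehyde (used as paraformaldehyde) | C=O | starting material
10 | (6S)-5-hydroxy-6-methyl-4-[(2R)-2-methylbutanoyl]-6-(3-methylbut-2-en-1-yl)-2-methylidenecyclohex-4-ene-1,3-dione (methylene trione) | CC[C@@H](C)C(=O)C1=C(O)[C@](C)(CC=C(C)C)C(=O)C(=C)C1=O | intermediate (not isolated)
11 | (6S)-3,5-dihydroxy-2-{[(1R,5S)-5-hydroxy-5-methylcyclopent-2-en-1-yl]methyl}-6-methyl-4-[(2R)-2-methylbutanoyl]-6-(3-methylbut-2-en-1-yl)cyclohexa-2,4-dien-1-one | CC[C@@H](C)C(=O)C1=C(O)[C@](C)(CC=C(C)C)C(=O)C(C[C@@H]2C=CC[C@]2(C)O)=C1O | intermediate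
12 | 1-chloropropan-2-one (chloroacetone) | CC(=O)CCl | starting material
13 | (2R,6S)-5-hydroxy-2-{[(1R,5S)-5-hydroxy-5-methylcyclopent-2-en-1-yl]methyl}-6-methyl-4-[(2R)-2-methylbutanoyl]-6-(3-methylbut-2-en-1-yl)-2-(2-oxopropyl)cyclohex-4-ene-1,3-dione (precursor of the key step) | CC[C@@H](C)C(=O)C1=C(O)[C@](C)(CC=C(C)C)C(=O)[C@](CC(C)=O)(C[C@@H]2C=CC[C@]2(C)O)C1=O | intermediate
14 | (1R,5S,3'S,3a'R,7'S,7a'R)-3',4,7'-trihydroxy-3',5,7'-trimethyl-3-[(2R)-2-methylbutanoyl]-5-(3-methylbut-2-en-1-yl)-3',3a',4',6',7',7a'-hexahydrospiro[cyclohex-3-ene-1,5'-indene]-2,6-dione (product of the key step) | CC[C@@H](C)C(=O)C1=C(O)[C@](C)(CC=C(C)C)C(=O)[C@]2(C[C@@H]3[C@@H](C=C[C@]3(C)O)[C@@](C)(O)C2)C1=O | intermediate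
15 | (1R,5S,3'S,3a'R,7'S,7a'R)-3',4,7'-trihydroxy-3',5,7'-trimethyl-3-[(2R)-2-methylbutanoyl]-5-(3-methylbut-2-en-1-yl)-1',2',3',3a',4',6',7',7a'-octahydrospiro[cyclohex-3-ene-1,5'-indene]-2,6-dione | CC[C@@H](C)C(=O)C1=C(O)[C@](C)(CC=C(C)C)C(=O)[C@]2(C[C@@H]3[C@@H](CC[C@]3(C)O)[C@@](C)(O)C2)C1=O | target

Total step count: 7. Longest linear sequence: 6 steps (4 → 6 → 8 → 11 → 13 → 14 → 15, steps 2 to 7); step 1 supplies 2 in a side branch.

Least certain steps

For step 6 (key step): a methyl ketone is a weak enophile toward a 1,2-disubstituted alkene. The reaction may therefore stall or, if forced, turn stepwise, with chloride capture of the C1' cation, erosion of the C7' configuration, or ionisation of the tertiary aluminium alkoxides. The fallback replaces the pericyclic closure by a deliberate cationic one. Setting out from 13, TiCl4 in CH2Cl2 at −78 °C would drive a Prins cyclisation in which the metal on the carbonyl oxygen hands chloride to C1' on the same face, which keeps the oxygen on the ring C side, and would give the 1'-chloro alcohol F1. Radical dechlorination (Bu3SnH, AIBN, PhMe, 80 °C) then removes the halogen and rejoins the route at 15, bypassing 14 and step 7.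

For step 4: the methylene trione 10 may be consumed by Michael addition of unreacted 8 or by hetero-Diels–Alder dimerisation faster than the poorly nucleophilic ring alkene of 2 can react. Cycloaddition of 2 through the carbonyl oxygen, or attack on the methyl face, would also divert material. The fallback builds the same bonds one at a time with established reactions, setting out from 2. A formaldehyde ene reaction ((CH2O)n, Me2AlCl, CH2Cl2, −78 to 0 °C), in which the aluminium alkoxide of 2 delivers the aldehyde to its own face, would give (1S,2S)-2-(hydroxymethyl)-1-methylcyclopent-3-en-1-ol F2. Selective oxidation of the primary alcohol (TEMPO, PhI(OAc)2, CH2Cl2) would give (1R,5S)-5-hydroxy-5-methylcyclopent-2-ene-1-carbaldehyde F3, used at once. Reductive Knoevenagel alkylation of 8 with this aldehyde (L-proline cat., diethyl 2,6-dimethyl-1,4-dihydropyridine-3,5-dicarboxylate, CH2Cl2, rt) rejoins the route at 11.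

For step 3: the ion pair may discriminate the two faces of the phenolate poorly, and alkylation at the free ring CH or at oxygen may compete. The fallback gives up catalyst control in favour of separation. Setting out from 6, prenylation with 7 under NaOMe/MeOH would give 8 together with its (6R) epimer F4. The pair is carried through steps 4 and 5, the epimer passing through the (6R) epimer of 11 F5 to the (2S,6R) diastereomer of 13 F6. At that stage the two series differ in the sense of ring A relative to the adjacent ring C stereocentres and are separated by chromatography, rejoining the route at 13.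

For step 5: methyl and prenyl differ only beyond their first carbon, so face selection may be low, and O-alkylation or base-induced aldol closure of the new 1,4-diketone may intervene. The fallback changes the electrophile type. Setting out from 11, Tsuji–Trost allylation (Pd(PPh3)4, zerovalent palladium, allyl methyl carbonate, THF, rt) would give the C1-allyl compound (2S,6S)-5-hydroxy-2-{[(1R,5S)-5-hydroxy-5-methylcyclopent-2-en-1-yl]methyl}-6-methyl-4-[(2R)-2-methylbutanoyl]-6-(3-methylbut-2-en-1-yl)-2-(prop-2-en-1-yl)cyclohex-4-ene-1,3-dione F7, which has the spatial arrangement of 13 (the descriptor at C2 changes by priority only). The bulky π-allyl cation should read the face difference better, and any O-allyl product re-ionises. Wacker oxidation of the terminal alkene (PdCl2, CuCl, O2, DMF/H2O) rejoins the route at 13.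

For step 7: the ring alkene is flanked by two fully substituted carbons, so its reduction may be slow enough for the prenyl alkene to begin to react. The fallback, setting out from 14, is homogeneous hydrogenation with RhCl(PPh3)3 (H2, 1 atm, benzene, rt), which leaves trisubstituted alkenes untouched and rejoins the route at 15 without any new compound.

Further compounds
F1 | step 6 | 1'-chloro derivative of 15 (chlorine on C1', configuration there undefined, all other centres as in 15) | CC[C@@H](C)C(=O)C1=C(O)[C@](C)(CC=C(C)C)C(=O)[C@]2(C[C@@H]3[C@@H](C(Cl)C[C@]3(C)O)[C@@](C)(O)C2)C1=O
F2 | step 4 | (1S,2S)-2-(hydroxymethyl)-1-methylcyclopent-3-en-1-ol | OC[C@@H]1C=CC[C@]1(C)O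
F3 | step 4 | (1R,5S)-5-hydroxy-5-methylcyclopent-2-ene-1-carbaldehyde | O=C[C@@H]1C=CC[C@]1(C)O
F4 | step 3 | (6R)-3,5-dihydroxy-6-methyl-4-[(2R)-2-methylbutanoyl]-6-(3-methylbut-2-en-1-yl)cyclohexa-2,4-dien-1-one (C5 epimer of 8) | CC[C@@H](C)C(=O)C1=C(O)[C@@](C)(CC=C(C)C)C(=O)C=C1O
F5 | step 3 | (6R)-3,5-dihydroxy-2-{[(1R,5S)-5-hydroxy-5-methylcyclopent-2-en-1-yl]methyl}-6-methyl-4-[(2R)-2-methylbutanoyl]-6-(3-methylbut-2-en-1-yl)cyclohexa-2,4-dien-1-one (C5 epimer of 11) | CC[C@@H](C)C(=O)C1=C(O)[C@@](C)(CC=C(C)C)C(=O)C(C[C@@H]2C=CC[C@]2(C)O)=C1O
F6 | step 3 | (2S,6R)-5-hydroxy-2-{[(1R,5S)-5-hydroxy-5-methylcyclopent-2-en-1-yl]methyl}-6-methyl-4-[(2R)-2-methylbutanoyl]-6-(3-methylbut-2-en-1-yl)-2-(2-oxopropyl)cyclohex-4-ene-1,3-dione (ring A diastereomer of 13) | CC[C@@H](C)C(=O)C1=C(O)[C@@](C)(CC=C(C)C)C(=O)[C@@](CC(C)=O)(C[C@@H]2C=CC[C@]2(C)O)C1=O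
F7 | step 5 | (2S,6S)-5-hydroxy-2-{[(1R,5S)-5-hydroxy-5-methylcyclopent-2-en-1-yl]methyl}-6-methyl-4-[(2R)-2-methylbutanoyl]-6-(3-methylbut-2-en-1-yl)-2-(prop-2-en-1-yl)cyclohex-4-ene-1,3-dione | CC[C@@H](C)C(=O)C1=C(O)[C@](C)(CC=C(C)C)C(=O)[C@](CC=C)(C[C@@H]2C=CC[C@]2(C)O)C1=O
F0 | step 7 | none | none
A1 | alternative 1 | dimethyl malonate | COC(=O)CC(=O)OC
A2 | alternative 1 | dimethyl (3S,3aR,7aR)-3-hydroxy-3-methyl-7-methylideneoctahydro-5H-indene-5,5-dicarboxylate | COC(=O)C1(C(=O)OC)C[C@@H]2[C@@H](CC[C@]2(C)O)C(=C)C1
A3 | alternative 2 | 3,5-dihydroxy-6-methyl-4-[(2R)-2-methylbutanoyl]-6-(3-methylbut-2-en-1-yl)-2-[4-(2-methyloxiran-2-yl)hex-5-enoyl]cyclohexa-2,4-dien-1-one (photosubstrate, configurations as in the SMILES) | CC[C@@H](C)C(=O)C1=C(O)C(C(=O)CC[C@H](C=C)[C@]2(C)CO2)=C(O)[C@@](C)(CC=C(C)C)C1=O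
A4 | alternative 2 | 3,5-dihydroxy-6-methyl-4-[(2R)-2-methylbutanoyl]-6-(3-methylbut-2-en-1-yl)-2-{[5-(2-methyloxiran-2-yl)-2-oxocyclopentyl]methyl}cyclohexa-2,4-dien-1-one (configurations as in the SMILES) | CC[C@@H](C)C(=O)C1=C(O)C(C[C@@H]2[C@@H](CCC2=O)[C@]3(C)CO3)=C(O)[C@@](C)(CC=C(C)C)C1=O
A5 | alternative 3 | methyl 2-methyl-2-(3-methylbut-2-en-1-yl)-3,5-dioxo-5-[3,7-dimethyl-3,7-bis(triethylsilyloxy)octahydro-1H-inden-5-yl]pentanoate (configurations as in the SMILES, C5' undefined) | COC(=O)[C@@](C)(CC=C(C)C)C(=O)CC(=O)C1C[C@@H]2[C@@H](CC[C@]2(C)O[Si](CC)(CC)CC)[C@@](C)(O[Si](CC)(CC)CC)C1
A6 | alternative 3 | 3-deacyl analogue of 15 as its 3',7'-bis(triethylsilyl) ether | C1=C(O)[C@](C)(CC=C(C)C)C(=O)[C@]2(C[C@@H]3[C@@H](CC[C@]3(C)O[Si](CC)(CC)CC)[C@@](C)(O[Si](CC)(CC)CC)C2)C1=O
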